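The runs were generated by integration for an exercise; scatter was added.

A flask charged with equal end groups that react one with one, and with nothing else, cannot keep a lasting remainder of either, yet the summer run, this same flask followed so far, seemed to be heading for one.

- summer: first end groups 0.80 M; second end groups 0.80 M; protic impurity 0.040 M; the very flask that is asked about, followed so far
- flask: first end groups 0.80 M; second end groups 0.800 M; protic impurity 0.0400 M; time 20 h

summer run (percent of the first end groups charged)

| time / h | links / % | first end groups / % |
|---|---|---|
| 0.200 | 56.5 | 43.5 |
| 0.333 | 68.2 | 31.9 |
| 0.417 | 72.1 | 28.0 |
| 0.667 | 79.7 | 19.4 |
| 1.00 | 86.2 | 15.2 |
| 1.50 | 88.2 | 11.6 |
| 2.50 | 91.3 | 8.1 |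

(standard deviation of a reading: 0.5 percentage points)

- each molecule carries two end groups: a chain counts once for every two ends that are left, dead ends included; the units are half of the end groups of the two monomers charged
- a link that another step uses up counts as cut, two dead ends; so do two ends of one kind that react with each other

- average number of monomer units in a chain (unreacted monomers counted as chains of one) at 20 h
- part of the first end groups that has reacted at 20 h

For equal ends that react with each other and with nothing else, the inverse of the fraction of first end groups left rises on a straight line. I read a slope of 6.49 /h from the first reading, but only 3.84 /h between the last readings, so the line bent downward.

I supposed that the protic impurity takes second end groups one for one, up to its whole charge, which makes them the limiting reagent. The dead share f, c(protic impurity) over c(first end groups) as charged, 5.00%, is then the part of the first end groups left without a partner. That gave me a conversion of 95.0%. With f as the chains per unit, the chain length is the inverse of f, 20.0.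

Near that floor, I reckoned the second end groups to decay pseudo-first-order, with half-life 2.13 h. I had put the floor in place of the mean level of first end groups, which the last reading of the summer run put at 8.1% to begin with, so this half-life errs on the long side. Even so, 8.20 half-lives remained after the last reading.

The forecast gave 17 and 95%, the same conversion as mine but a shorter chain, holding that “the reaction is stalling”.

The flask gave 16.4 and 95.4%.

    first end groups + second end groups → links (k = 0.140 /M/min)
    links → over-reaction product (k = 1.30 × 10⁻⁵ /min)
    second end groups + protic impurity → quenched reagent (k = 0.120 /M/min)

In the flask, links and quenched reagent formed while second end groups lasted: the second end groups stood at 4.79% of their charge after 2.00 h, when the quench had 94% of its turnover up to the asked time behind it. Over-reaction product then rose from 0.708% at 10.0 h to 1.44% at 20.0 h, while the chain length went from 18.1 to 16.4, not my 20.0. With 7.2% of the impurity still there, f becomes 4.64%, and the flask held 4.65% of first end groups.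

In the neighbour with 0.016 M of impurity, f is 2.00%, giving a conversion of 98.0% and a chain length of 50.0. That flask gave 97.9% and 28.2.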